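The data stem from a simulated flask with constants of no real substance, noise included.

The closed, stirred flask holds the charge below, and the same impurity and partner charges stand in the dawn, dusk and winter runs.

| flask | starting material | coupling partner | protic impurity | free catalyst | remark |
|---|---|---|---|---|---|
| dawn | 0.40 M | 1.2 M | 0.12 M | 62 mM | run made earlier |
| dusk | 0.40 M | 1.2 M | 0.12 M | 97 mM | run made earlier |
| winter | 0.80 M | 1.2 M | 0.12 M | 44 mM | run made earlier |
| flask | 0.40 M | 1.20 M | 0.120 M | 44 mM |  |

| run | time / s | target / % | starting material / % |
|---|---|---|---|
| dawn | 10.0 | 0.8 | 93.8 |
| dawn | 20.0 | 2.4 | 89.4 |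
| dawn | 30.0 | 3.1 | 85.5 |
| dawn | 60.0 | 4.8 | 78.4 |
| dawn | 120 | 9.0 | 69.2 |
| dusk | 10.0 | 0 | 91.7 |
| dusk | 30.0 | 5.4 | 84.4 |
| dusk | 60.0 | 8.1 | 75.0 |
| dusk | 80.0 | 11.8 | 70.8 |
| dusk | 120 | 13.3 | 65.0 |
| winter | 10.0 | 0 | 95.2 |
| winter | 20.0 | 0.3 | 92.1 |
| winter | 30.0 | 2.5 | 89.2 |
| winter | 60.0 | 4.6 | 84.1 |
| winter | 120 | 6.7 | 78.7 |

(scatter of a reading: 0.5 percentage points)

- the analysis behind the earlier runs scatters by 0.5 percentage points, standard deviation
- no earlier run changes the charge of coupling partner; that part of a forecast is a guess

* apparent order in coupling partner when 20% of the starting material are converted (percent change of the rate of making target for one percent more coupling partner charged)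
* apparent order in free catalyst when 20% of the starting material are converted (percent change of the rate of making target for one percent more free catalyst charged)

Free catalyst is the first setting. By hand, a rate taken at fixed conversion has fixed starting material, so the order in free catalyst is one. The winter run, with the flask's catalyst charge, adds a correction. Its target gains 4.6% by 60.0 s, then 2.1 percentage points in the next 60.0 s, which is less than the first gain. Read as catalyst deactivation, the two gains give a reading of the fading in the winter run:

fading rate = ln(first gain / second gain) / interval = 0.0131 /s

Interpolating the starting material, dawn reaches 20% conversion at 53.2 s and dusk at 44.0 s. The dusk run, with more catalyst, gets there sooner than the dawn run, and the two times give a reading of the sensitivity: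

time sensitivity = ln(dawn time / dusk time) / ln(dusk catalyst / dawn catalyst) = 0.424

flask time = dawn time × (dawn catalyst / flask catalyst)^sensitivity = 61.6 s

In this reckoning the order is one at a very short wait. With a longer wait, the richer dusk charge arrives earlier than the dawn charge and with less activity faded, and the two ends join:

excess = fading rate × flask time × time sensitivity = 0.341

This order excess is the part of the order in free catalyst above one. It puts the order at 1.34, as a reading that carries the scatter of the gains and times behind it.

Coupling partner is the second setting. By hand its order is one, but no run changes its charge, so one plus an unread excess stands as a guess.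

Starting material is the third. The flask's 0.40 M matches dawn and dusk, while winter's 0.80 M differs, and the fading read in the winter run is taken over unchanged for the flask, as an assumption.

The forecast gives 1 for coupling partner and 0.97 for free catalyst, lower than the order reckoned here: “At fixed conversion, SM is fixed, so ord_C is about 1.”

The flask gives 1.3 for coupling partner and 1.4 for free catalyst.

    starting material + free catalyst ⇌ catalyst intermediate A (K = 0.300 /M, k = 3.30 /M/s)
    coupling partner + catalyst intermediate A → catalyst intermediate B (k = 0.130 /M/s)
    catalyst intermediate B → by-product + catalyst intermediate C (k = 0.160 /s)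
    catalyst intermediate C ⇌ free catalyst + target (K = 1.30 M, k = 0.170 /s)
    starting material + protic impurity → quenched substrate (k = 0.0300 /M/s)
    free catalyst ⇌ dormant form (K = 23.0, k = 0.0230 /s)

The flask reaches 20% conversion at 1.04 min. At 1.00 min, the flask's free catalyst stands at 27.5% and its dormant form at 63.7% of the catalyst charged. With the flask's own time, the order excess comes to 0.347, and the flask's order in free catalyst stands 0.400 above one.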